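## Retrosynthetic overview

- The target arises from an (E)-stilbene pentabenzyl ether by one hydrogenation that saturates the C=C bond and cleaves five benzyl ethers.
- Feature used: in ring A (C1 OMe, C2 H, C3 O, C4 ArCH2, C5 bridge carbon, C6 ArCH2), C5 lies between two identical 4-oxybenzyl groups on C4 and C6. One palladium/norbornene relay on an aryl iodide with iodine on C5 forms C4–CH2 and C6–CH2 (from 4-(benzyloxy)benzyl chloride) and C5–CH= (from the ring-B styrene).
- The aryl iodide comes from 1-iodo-3,5-dimethoxybenzene by mono-demethylation and O-benzylation. The ring-B styrene comes from 3-bromo-5-hydroxybenzaldehyde by O-benzylation, Wittig methylenation and Negishi benzylation with the zinc reagent of the same benzylic chloride.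
- No ring is formed in the route (all six benzene rings are bought) and the target has no stereocentre.

Key step: step 6

Remark: ring A is numbered C1 (OMe), C2 (H), C3 (O), C4, C5 (bridge), C6 throughout; the alkene geometry of the stilbene has no bearing on the target because the alkene is saturated in step 7.

## Route

Step 1
Reactants: 1 1-iodo-3,5-dimethoxybenzene
Product: 2 3-iodo-5-methoxyphenol
Conditions: BBr3 (1.0 equiv), CH2Cl2, −78 °C to 0 °C; MeOH/H2O quench; chromatography (diether recycled)
Reagents that add atoms: none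
Why: Lewis-acid O-demethylation with one equivalent of BBr3 should stop mainly at the mono-phenol, because the first cleavage ties the boron up as an aryloxyboron species and diether and diol are easily separated by polarity; the C–I bond is inert to BBr3.

Step 2
Reactants: 2 3-iodo-5-methoxyphenol
Product: 3 1-(benzyloxy)-3-iodo-5-methoxybenzene
Conditions: BnBr (1.1 equiv), K2CO3, DMF, 25 °C
Reagents that add atoms: benzyl bromide, BrCc1ccccc1
Why: Williamson ether synthesis, the phenoxide displacing bromide from benzyl bromide by SN2; the aryl iodide does not react under these conditions.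

Step 3
Reactants: 4 3-bromo-5-hydroxybenzaldehyde
Product: 5 3-(benzyloxy)-5-bromobenzaldehyde
Conditions: BnBr (1.1 equiv), K2CO3, DMF, 25 °C
Reagents that add atoms: benzyl bromide, BrCc1ccccc1
Why: Williamson ether synthesis on a phenol; the non-enolisable aldehyde and the aryl bromide are untouched by carbonate and benzyl bromide.

Step 4
Reactants: 5 3-(benzyloxy)-5-bromobenzaldehyde
Product: 6 1-(benzyloxy)-3-bromo-5-vinylbenzene
Conditions: Ph3PCH3Br (1.3 equiv), KOtBu (1.25 equiv), THF, 0 °C to 25 °C
Reagents that add atoms: methyltriphenylphosphonium bromide, C[P+](c1ccccc1)(c1ccccc1)c1ccccc1.[Br-]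
Why: Wittig methylenation of a non-enolisable aryl aldehyde; it is placed before the cross-coupling because the benzylic zinc reagent of step 5 would add to an aldehyde but not to a vinyl group.

Step 5
Reactants: 6 1-(benzyloxy)-3-bromo-5-vinylbenzene; 7 4-(benzyloxy)benzyl chloride
Product: 9 1-(benzyloxy)-3-[4-(benzyloxy)benzyl]-5-vinylbenzene, via 4-(benzyloxy)benzylzinc chloride 8 (not isolated)
Conditions: 7, Zn dust (1.5 equiv), LiCl (1.5 equiv), THF, 25 °C; then 6, Pd(OAc)2 (2 mol%), SPhos (4 mol%), THF, 25 °C
Reagents that add atoms: zinc, [Zn] (kept in intermediate 8 only, not in 9)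
Why: LiCl-promoted zinc insertion into the benzylic C–Cl bond followed by Negishi sp3–sp2 coupling; with the dialkylbiarylphosphine ligand the coupling should run at 25 °C, where the aryl palladium intermediate does not engage the vinyl group and the benzyl ethers are inert.

Step 6
Reactants: 3 1-(benzyloxy)-3-iodo-5-methoxybenzene (1.0 equiv); 7 4-(benzyloxy)benzyl chloride (3 equiv); 9 1-(benzyloxy)-3-[4-(benzyloxy)benzyl]-5-vinylbenzene (1.3 equiv)
Product: 10 (E)-1-(benzyloxy)-2,4-bis[4-(benzyloxy)benzyl]-3-{2-[3-(benzyloxy)-5-(4-(benzyloxy)benzyl)phenyl]ethenyl}-5-methoxybenzene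
Conditions: Pd(OAc)2 (10 mol%), P(2-furyl)3 (20 mol%), norbornene (2 equiv), Cs2CO3 (4 equiv), MeCN, 85 °C, sealed vessel, argon
Reagents that add atoms: none
Why: Catellani reaction (palladium/norbornene ortho,ortho′-dialkylation with Heck termination): zerovalent palladium inserts into the C5–I bond, norbornene inserts, and the norbornyl palladium metalates C4–H to a five-membered palladacycle, which adds benzylic chloride 7 to give tetravalent palladium and reductively eliminates the C4–CH2 bond; the same relay then benzylates C6. Only when both ortho positions are filled does steric pressure force β-carbon elimination of norbornene, so the C5 aryl palladium that meets styrene 9 already carries both benzyl groups; syn-insertion and syn-β-hydride elimination give the E-alkene. The closest known reaction type is the three-component double ortho-alkylation/Heck coupling of aryl iodides having two free ortho positions with primary alkyl halides and styrenes or acrylates; benzylic halides are known to add to such palladacycles but are the less usual alkylating partner. No ring is closed and no stereocentre is formed. The selectivities needed are aryl iodide before benzylic chloride in oxidative addition (the C–I insertion is far faster), norbornene before styrene at the first aryl palladium (strained alkene in excess), and alkylation before Heck coupling (norbornene is not expelled until C4 and C6 are both substituted). Each ortho C–H is flanked by an alkoxy group, which makes the second palladation the demanding event; the two oxygen substituents are small, can turn their alkyl groups toward C2–H, and leave C2 out of reach of the palladacycle.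

Step 7
Reactants: 10 (E)-stilbene pentabenzyl ether
Product: 11 2,4-bis(4-hydroxybenzyl)-3-{2-[3-hydroxy-5-(4-hydroxybenzyl)phenyl]ethyl}-5-methoxyphenol (CNP0204120.0)
Conditions: H2 (3 bar), Pd/C (10 wt% Pd), THF/MeOH (1:1), 25 °C
Reagents that add atoms: none
Why: heterogeneous catalytic hydrogenation should saturate the disubstituted stilbene alkene and hydrogenolyse the five aryl benzyl ethers in one operation, while the aryl methyl ether and the diarylmethane C–C bonds are stable to these conditions.

## Compound list

1 | 1-iodo-3,5-dimethoxybenzene | COc1cc(I)cc(OC)c1 | starting material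
2 | 3-iodo-5-methoxyphenol | COc1cc(O)cc(I)c1 | intermediate
3 | 1-(benzyloxy)-3-iodo-5-methoxybenzene | COc1cc(I)cc(OCc2ccccc2)c1 | intermediate
4 | 3-bromo-5-hydroxybenzaldehyde | O=Cc1cc(O)cc(Br)c1 | starting material
5 | 3-(benzyloxy)-5-bromobenzaldehyde | O=Cc1cc(Br)cc(OCc2ccccc2)c1 | intermediate
6 | 1-(benzyloxy)-3-bromo-5-vinylbenzene | C=Cc1cc(Br)cc(OCc2ccccc2)c1 | intermediate
7 | 4-(benzyloxy)benzyl chloride | ClCc1ccc(OCc2ccccc2)cc1 | starting material
8 | 4-(benzyloxy)benzylzinc chloride (THF solution, LiCl complex) | Cl[Zn]Cc1ccc(OCc2ccccc2)cc1 | intermediate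
9 | 1-(benzyloxy)-3-[4-(benzyloxy)benzyl]-5-vinylbenzene | C=Cc1cc(OCc2ccccc2)cc(Cc2ccc(OCc3ccccc3)cc2)c1 | intermediate
10 | (E)-1-(benzyloxy)-2,4-bis[4-(benzyloxy)benzyl]-3-{2-[3-(benzyloxy)-5-(4-(benzyloxy)benzyl)phenyl]ethenyl}-5-methoxybenzene | COc1cc(OCc2ccccc2)c(Cc2ccc(OCc3ccccc3)cc2)c(/C=C/c2cc(OCc3ccccc3)cc(Cc3ccc(OCc4ccccc4)cc3)c2)c1Cc1ccc(OCc2ccccc2)cc1 | intermediate
11 | 2,4-bis(4-hydroxybenzyl)-3-{2-[3-hydroxy-5-(4-hydroxybenzyl)phenyl]ethyl}-5-methoxyphenol | COc1cc(O)c(Cc2ccc(O)cc2)c(CCc2cc(O)cc(Cc3ccc(O)cc3)c2)c1Cc1ccc(O)cc1 | target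

## Step count and risks

Total step count: 7. Longest linear sequence: 5 steps (4 → 5 → 6 → 9 → 10 → 11; steps 3, 4, 5, 6, 7).

**Step 6 (most likely to fail).** The second ortho palladation must take place at a C–H bond wedged between the norbornyl-bearing carbon and an alkoxy group. It competes with:
- early loss of norbornene and Heck coupling of un- or mono-benzylated aryl palladium;
- consumption of the electron-rich benzylic chloride by zerovalent palladium or carbonate;
- cyclisation of the final aryl palladium onto an ortho benzyl ring.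

Fallback: it sets out from 3 (with 8 and 9 as partners) and comes back at 11, making the three bonds one after another by electrophilic bromination and cross-coupling. NBS (2.1 equiv, MeCN, 0 to 25 °C, dark) should brominate 3 at the two positions para to an alkoxy group, which are the two positions ortho to iodine, to give 1-(benzyloxy)-2,4-dibromo-3-iodo-5-methoxybenzene F1. Styrene 9 is hydroborated with 9-BBN (THF, 25 °C) to 9-{2-[3-(benzyloxy)-5-(4-(benzyloxy)benzyl)phenyl]ethyl}-9-borabicyclo[3.3.1]nonane F2. This is coupled in the same flask with F1 at the more reactive C–I bond (B-alkyl Suzuki–Miyaura coupling; PdCl2(dppf), K3PO4, THF/H2O, 50 °C) to give 1-(benzyloxy)-2,4-dibromo-3-{2-[3-(benzyloxy)-5-(4-(benzyloxy)benzyl)phenyl]ethyl}-5-methoxybenzene F3. Double Negishi coupling of F3 with zinc reagent 8 (2.6 equiv, Pd(OAc)2, SPhos, THF, 50 °C) should give 1-(benzyloxy)-2,4-bis[4-(benzyloxy)benzyl]-3-{2-[3-(benzyloxy)-5-(4-(benzyloxy)benzyl)phenyl]ethyl}-5-methoxybenzene F4. Hydrogenolysis of the five benzyl ethers (H2, Pd/C, THF/MeOH) then gives 11.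

**Step 5.** Wurtz-type homocoupling of the electron-rich benzylic chloride during zinc insertion, or slow transmetalation that lets the aryl palladium intermediate attack the vinyl group, would erode the coupling.

Fallback: it sets out from 6 and comes back at 9, with the polarity of the two partners reversed. Miyaura borylation of 6 (B2pin2, PdCl2(dppf), KOAc, dioxane, 80 °C) should give 2-[3-(benzyloxy)-5-vinylphenyl]-4,4,5,5-tetramethyl-1,3,2-dioxaborolane F5. Suzuki–Miyaura coupling of F5 with benzylic chloride 7 (PdCl2(dppf), K3PO4, THF/H2O, 65 °C) forms the same aryl–CH2 bond without any organozinc reagent and gives 9.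

**Step 7.** Hydrogenolysis of five benzyl ethers may stall part-way through catalyst poisoning by iodide or phosphine residues from step 6, or through poor solubility of partly deprotected phenols, leaving mixtures.

Fallback: it sets out from 10 and comes back at 11, with the ethers cleaved by a Lewis acid instead of by hydrogenolysis. BCl3 (10 equiv) with pentamethylbenzene (15 equiv) as benzyl-cation scavenger in CH2Cl2 at −78 °C should remove the five benzyl groups while leaving the aryl methyl ether and the alkene, giving 2,4-bis(4-hydroxybenzyl)-3-{(E)-2-[3-hydroxy-5-(4-hydroxybenzyl)phenyl]ethenyl}-5-methoxyphenol F6. Simple saturation of the alkene (H2 at 1 bar, Pd/C, MeOH, 25 °C) then gives 11.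

## Further compounds

F1 | step 6 | 1-(benzyloxy)-2,4-dibromo-3-iodo-5-methoxybenzene | COc1cc(OCc2ccccc2)c(Br)c(I)c1Br
F2 | step 6 | 9-{2-[3-(benzyloxy)-5-(4-(benzyloxy)benzyl)phenyl]ethyl}-9-borabicyclo[3.3.1]nonane | C1CC2CCCC(C1)B2CCc1cc(OCc2ccccc2)cc(Cc2ccc(OCc3ccccc3)cc2)c1
F3 | step 6 | 1-(benzyloxy)-2,4-dibromo-3-{2-[3-(benzyloxy)-5-(4-(benzyloxy)benzyl)phenyl]ethyl}-5-methoxybenzene | COc1cc(OCc2ccccc2)c(Br)c(CCc2cc(OCc3ccccc3)cc(Cc3ccc(OCc4ccccc4)cc3)c2)c1Br
F4 | step 6 | 1-(benzyloxy)-2,4-bis[4-(benzyloxy)benzyl]-3-{2-[3-(benzyloxy)-5-(4-(benzyloxy)benzyl)phenyl]ethyl}-5-methoxybenzene | COc1cc(OCc2ccccc2)c(Cc2ccc(OCc3ccccc3)cc2)c(CCc2cc(OCc3ccccc3)cc(Cc3ccc(OCc4ccccc4)cc3)c2)c1Cc1ccc(OCc2ccccc2)cc1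
F5 | step 5 | 2-[3-(benzyloxy)-5-vinylphenyl]-4,4,5,5-tetramethyl-1,3,2-dioxaborolane | C=Cc1cc(OCc2ccccc2)cc(B2OC(C)(C)C(C)(C)O2)c1
F6 | step 7 | 2,4-bis(4-hydroxybenzyl)-3-{(E)-2-[3-hydroxy-5-(4-hydroxybenzyl)phenyl]ethenyl}-5-methoxyphenol | COc1cc(O)c(Cc2ccc(O)cc2)c(/C=C/c2cc(O)cc(Cc3ccc(O)cc3)c2)c1Cc1ccc(O)cc1
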